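The data were generated by integration with made-up constants, noise included.

Every partner molecule charged can be in one of three places: still partner, bound to substrate, or decomposed. You asked for a quick number and suspected that the hottest flask wastes its partner, so I started from that balance.

common to all: partner 0.0203 M; second reagent 0.0174 M
- eta: substrate 0.015 M; third reagent 0.116 M; temperature 81 °C; run made earlier
- zeta: substrate 0.022 M; third reagent 0.116 M; temperature 106 °C; run made earlier
- theta: substrate 0.029 M; third reagent 0.23 M; temperature 81 °C; run made earlier
- red: substrate 0.029 M; third reagent 0.116 M; temperature 100 °C; time 80 min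
- blue: substrate 0.029 M; third reagent 0.116 M; temperature 85 °C; time 80 min
- teal: substrate 0.029 M; third reagent 0.116 M; temperature 70 °C; time 80 min
- amber: substrate 0.029 M; third reagent 0.116 M; temperature 115 °C; time 80 min

| run | time / min | target / % | substrate / % |
|---|---|---|---|
| eta | 15.0 | 0 | 94.6 |
| eta | 50.0 | 0.9 | 84.9 |
| eta | 80.0 | 3.6 | 78.5 |
| eta | 120 | 7.4 | 71.6 |
| eta | 180 | 14.5 | 64.7 |
| eta | 240 | 21.5 | 59.3 |
| zeta | 8.00 | 0.5 | 90.0 |
| zeta | 12.0 | 0.9 | 86.6 |
| zeta | 20.0 | 3.0 | 81.3 |
| zeta | 40.0 | 9.3 | 75.2 |
| zeta | 60.0 | 15.0 | 73.8 |
| zeta | 90.0 | 20.8 | 72.8 |
| theta | 50.0 | 1.7 | 86.0 |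
| theta | 90.0 | 5.4 | 77.6 |
| theta | 150 | 12.2 | 71.6 |
| theta | 180 | 15.4 | 68.8 |
| theta | 240 | 20.5 | 65.8 |

(readings scatter by 0.3 percentage points)

1. the best flask by amount of target, in percent of the substrate charged; "all alike" if 1.5 percentage points covers them all (red / blue / teal / amber / all alike)
2. amount of target at the end, in percent of the substrate charged, red
3. amount of target at the end, in percent of the substrate charged, blue
4. amount of target at the end, in percent of the substrate charged, teal
5. amount of target at the end, in percent of the substrate charged, amber

Both losses of partner are first order in partner, so the clock drops out and the ratio of the two losses is what counts. I called the split level the substrate level, as a multiple of amber's substrate charge, at which a partner molecule is equally likely to decompose or to bind substrate. Adding up the small steps as substrate thins gives a rule for a flask whose partner is gone, with every amount in substrate charges: partner charged = substrate consumed + split level × ln(substrate charged / substrate left).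

Zeta lost 1 percentage point of substrate between its last two readings, less than the 6.1 points between its third and fourth, so I took its partner as nearly gone. Its last reading then gave a split level of 1.56. Amber's partner charge is 0.700 of its substrate charge, so the rule let amber consume 24.8% of its substrate, and I expected no more target than that. I treated this as a ceiling, since amber at 115 °C is hotter than zeta at 106 °C. Eta, at 81 °C, read 3.6% target at 80.0 min, so I expected little from teal and blue.

The forecast said amber: 12.5% for red, 5.5% for blue, 0.7% for teal and 19% for amber, on the ground that “the lag still outweighs the lost partner”. Its amber figure stands under my ceiling, which is my own reckoning and not the forecast's.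

The flasks gave amber as best, with 14.8% for red, 4.87% for blue, 0.616% for teal and 18.5% for amber.

    substrate + partner → intermediate A (k = 0.00967 L mol⁻¹ s⁻¹, Ea = 65.0 kJ mol⁻¹)
    second reagent + intermediate A → intermediate B (k = 0.0341 L mol⁻¹ s⁻¹, Ea = 51.0 kJ mol⁻¹)
    third reagent + intermediate B → target (k = 0.00912 L mol⁻¹ s⁻¹, Ea = 77.0 kJ mol⁻¹)
    2 third reagent → homo dimer (k = 8.42 × 10⁻⁴ L mol⁻¹ s⁻¹, Ea = 95.0 kJ mol⁻¹)
    partner → decomposed reagent (k = 3.32 × 10⁻⁴ s⁻¹, Ea = 109 kJ mol⁻¹)
    (constants at 100 °C)

Left ten times as long, amber kept 78.8% of its substrate, with partner, the first to run out, at 0% of its charge. That reads as a split level of 2.05, higher than zeta's. In the neighbouring flask, amber with 0.081 M of partner, the charge is 2.79 substrate charges at the same temperature. The rule then consumes 64.7% of the substrate. That flask kept 35.1% of its substrate at 80.0 min and held 46.0% target.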